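**Retrosynthetic overview**
- Target ⇐ 3-docosyl-2,5-dimethoxy-1,4-benzoquinone by selective acid hydrolysis of the methoxy group next to the chain; that ⇐ 3-docosyl-2,5-dihydroxy-1,4-benzoquinone by exhaustive O-methylation.
- Key C–C disconnection (ring C3 to chain C1'): intermolecular Knoevenagel-type aldol condensation of 2,5-dihydroxy-1,4-benzoquinone (enolic carbon as donor) with docosanal, the alkylidene being reduced in the same flask by Hantzsch ester.
- Docosanal ⇐ 1-docosanol by oxidation.
- Rings: the only ring, the quinone ring, is bought intact in 2,5-dihydroxy-1,4-benzoquinone; no ring is formed.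

Assumption: the SMILES holds no stereocentre and no stereogenic double bond, so the target is achiral and the one structure drawn is made; the chain is read as unbranched docosyl (22 carbons, C29H50O4).

**Route**

Step 1
Reactants: 1 1-docosanol (behenyl alcohol)
Product: 2 docosanal
Conditions: TEMPO (2,2,6,6-tetramethylpiperidin-1-oxyl, 0.1 equiv), PhI(OAc)2 (1.1 equiv), CH2Cl2, 30 °C, 4 h
Reagents that add atoms: none
Why: TEMPO-catalysed alcohol oxidation with PhI(OAc)2 as terminal oxidant stops at the aldehyde under anhydrous conditions, and no stereocentre is formed.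

Step 2
Reactants: 2 docosanal; 3 2,5-dihydroxy-1,4-benzoquinone (1.5 equiv)
Product: 5 3-docosyl-2,5-dihydroxy-1,4-benzoquinone, via alkylidene trione 4 (not isolated)
Conditions: L-proline (0.2 equiv), Hantzsch ester (diethyl 2,6-dimethyl-1,4-dihydropyridine-3,5-dicarboxylate, 1.1 equiv), CH2Cl2, 25 °C, 24 h
Reagents that add atoms: none
Why: In this three-component reductive alkylation (Knoevenagel-type aldol condensation) the enolic C3 of the vinylogous acid 3 adds to the proline-activated aldehyde and loses water to give 4, which the Hantzsch ester reduces at once by conjugate hydride transfer; excess 3 holds back 3,6-dialkylation and no stereocentre is formed.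

Step 3
Reactants: 5 3-docosyl-2,5-dihydroxy-1,4-benzoquinone
Product: 6 3-docosyl-2,5-dimethoxy-1,4-benzoquinone
Conditions: Me2SO4 (4 equiv), K2CO3 (4 equiv), acetone, reflux, 6 h
Reagents that add atoms: dimethyl sulfate, COS(=O)(=O)OC
Why: Both hydroxyls are vinylogous carboxylic acids whose potassium salts undergo Williamson-type O-methylation with the hard electrophile Me2SO4, the excess driving the hindered hydroxyl next to the chain to completion; no stereocentre is formed.

Step 4
Reactants: 6 3-docosyl-2,5-dimethoxy-1,4-benzoquinone
Product: 7 2-hydroxy-5-methoxy-3-docosyl-1,4-benzoquinone (target)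
Conditions: 70% aq HClO4, 1,4-dioxane, 25 °C, 12 h (stopped at full conversion of 6)
Reagents that add atoms: water, O
Why: In this acid-catalysed addition–elimination hydrolysis of a vinylogous ester, the methoxy flanked by the docosyl chain and a carbonyl is twisted out of conjugation and is cleaved selectively, while the unhindered 5-methoxy stays, and the new enol is held by a hydrogen bond to the neighbouring carbonyl; no stereocentre is formed.

**Compound list**
1 | 1-docosanol (behenyl alcohol) | CCCCCCCCCCCCCCCCCCCCCCO | starting material
2 | docosanal | CCCCCCCCCCCCCCCCCCCCCC=O | intermediate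
3 | 2,5-dihydroxy-1,4-benzoquinone | O=C1C=C(O)C(=O)C=C1O | starting material
4 | 3-docosylidene-5-hydroxycyclohex-5-ene-1,2,4-trione (alkene geometry not defined, formed and reduced in the flask) | CCCCCCCCCCCCCCCCCCCCCC=C1C(=O)C(O)=CC(=O)C1=O | intermediate
5 | 3-docosyl-2,5-dihydroxy-1,4-benzoquinone | CCCCCCCCCCCCCCCCCCCCCCC1=C(O)C(=O)C=C(O)C1=O | intermediate
6 | 3-docosyl-2,5-dimethoxy-1,4-benzoquinone | CCCCCCCCCCCCCCCCCCCCCCC1=C(OC)C(=O)C=C(OC)C1=O | intermediate
7 | 2-hydroxy-5-methoxy-3-docosyl-1,4-benzoquinone (achiral) | CCCCCCCCCCCCCCCCCCCCCCC1=C(O)C(=O)C=C(OC)C1=O | target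

**Count**
Total step count: 4. Longest linear sequence: 4 steps (1 → 2 → 5 → 6 → 7).

**Steps most likely to fail, each with a fallback**

Step 2 (reductive alkylation). The risks are a second alkylation at C6, and slow conversion because 3 is poorly soluble and the aldehyde is waxy. The fallback sets out from 1-docosanol 1 and comes back to the route at 3-docosyl-2,5-dimethoxy-1,4-benzoquinone 6. Compound 1 is heated with 48% HBr and concentrated H2SO4 to give 1-bromodocosane F1. Bought 1,2,4,5-tetramethoxybenzene F2 is deprotonated between two methoxy groups with n-BuLi in THF at 0 °C to give (2,3,5,6-tetramethoxyphenyl)lithium F3. F3 is alkylated with F1 in THF/DMPU to give 3-docosyl-1,2,4,5-tetramethoxybenzene F4. Oxidative demethylation of F4 with (NH4)2Ce(NO3)6 in MeCN/water at 0 °C gives 6; both possible para-quinones are the same compound, so no regiochemical question arises. The route then continues with step 4.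

Step 4 (selective hydrolysis). The risks are cleavage of the wrong methoxy group or of both. The fallback sets out from 2,5-dihydroxy-1,4-benzoquinone 3 (with docosanal 2 from step 1) and comes back at the target 7; it fixes the methoxy position before the chain is attached. Compound 3 is heated in methanol with HCl to give 2,5-dimethoxy-1,4-benzoquinone F5. One equivalent of NaOH in aqueous methanol, then HCl, removes a single methyl group to give 2-hydroxy-5-methoxy-1,4-benzoquinone F6, because the mono-anion resists a second hydroxide attack. F6 has only one enolic carbon; under the conditions of step 2 it condenses with 2 to give 3-docosylidene-5-methoxycyclohex-5-ene-1,2,4-trione F7, which is not isolated and is reduced by Hantzsch ester to 7.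

Step 3 (exhaustive methylation). The risks are incomplete methylation of the hindered hydroxyl, C-methylation at C6, or loss of the quinone to base. The fallback sets out from 3-docosyl-2,5-dihydroxy-1,4-benzoquinone 5 and comes back at the target 7, leaving out 6. Compound 5 is heated in methanol with catalytic H2SO4. This is an acid-catalysed, equilibrium-controlled etherification of a vinylogous acid, which takes place at the unhindered 5-hydroxyl only; the hindered ether is the one that acid cleaves. The fallback makes no compound outside the compound list (entry F0).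

**Further compounds**
F1 | step 2 | 1-bromodocosane | CCCCCCCCCCCCCCCCCCCCCCBr
F2 | step 2 | 1,2,4,5-tetramethoxybenzene (bought) | COc1cc(OC)c(OC)cc1OC
F3 | step 2 | (2,3,5,6-tetramethoxyphenyl)lithium | [Li]c1c(OC)c(OC)cc(OC)c1OC
F4 | step 2 | 3-docosyl-1,2,4,5-tetramethoxybenzene | CCCCCCCCCCCCCCCCCCCCCCc1c(OC)c(OC)cc(OC)c1OC
F5 | step 4 | 2,5-dimethoxy-1,4-benzoquinone | COC1=CC(=O)C(OC)=CC1=O
F6 | step 4 | 2-hydroxy-5-methoxy-1,4-benzoquinone | COC1=CC(=O)C(O)=CC1=O
F7 | step 4 | 3-docosylidene-5-methoxycyclohex-5-ene-1,2,4-trione | CCCCCCCCCCCCCCCCCCCCCC=C1C(=O)C(OC)=CC(=O)C1=O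
F0 | step 3 | none | none
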